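The lavandulyl stereocentre comes from an auxiliary-controlled alkylation, and C2 is set by a chiral catalyst in the key step. The facial sense of that catalyst is assumed, not established.

**Strategy**

Ring C is disconnected at O1–C2 and at C4–C4a, so that C2–C3–C4 and ring B arrive as one cinnamoyl unit. The key step exploits the ortho relationship in ring A between O1 on C8a and the unsubstituted C4a: the cinnamoyl group is first hung on O1 as an aryl ester, irradiation shifts the acyl carbon from O1 to C4a (photo-Fries rearrangement), and the phenol thus liberated adds to the enone under a chiral thiourea catalyst, closing the pyranone and setting C2 in the same flask. The precursor is an open-chain (E)-cinnamate of a lavandulylated phloroglucinol ether; the ester oxygen marks which oxygen becomes O1, and C8 is blocked by the lavandulyl group.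

Key step: step 11

Remark (assumption): compounds 1, 2, 5, 10, 13 and 15 are taken as commercially available.
Remark (assumption): the epi-quinidine-derived thiourea is taken to give the 2S sense in step 11; were the sense opposite, its epi-quinine-derived pseudoenantiomer would be used with no other change.

**Route**

Step 1
Reactants: 1 (S)-4-benzyl-2-oxazolidinone; 2 3-methylbut-2-enoyl chloride
Product: 4 (S)-4-benzyl-3-(3-methylbut-2-enoyl)oxazolidin-2-one, via N-lithio oxazolidinone 3 (not isolated)
Conditions: n-BuLi, THF, −78 °C; then 2, −78 to 0 °C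
Reagents that add atoms: none
Why: N-acylation of the lithiated Evans auxiliary with an acid chloride should give the imide cleanly; no stereocenter is formed.

Step 2
Reactants: 4 (S)-4-benzyl-3-(3-methylbut-2-enoyl)oxazolidin-2-one; 5 prenyl bromide (1-bromo-3-methylbut-2-ene)
Product: 7 (S)-4-benzyl-3-[(2S)-5-methyl-2-(prop-1-en-2-yl)hex-4-enoyl]oxazolidin-2-one, via sodium Z-dienolate 6 (not isolated)
Conditions: NaN(SiMe3)2, THF, −78 °C; then 5, −78 to −30 °C
Reagents that add atoms: none
Why: γ-deprotonation should give the chelated Z-dienolate, which is alkylated at the α-carbon on the face opposite the benzyl group (Evans asymmetric alkylation in its deconjugative form), setting the 2S centre that becomes the R-configured lavandulyl carbon of the target.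

Step 3
Reactants: 7 (S)-4-benzyl-3-[(2S)-5-methyl-2-(prop-1-en-2-yl)hex-4-enoyl]oxazolidin-2-one
Product: 8 (S)-lavandulol [(2S)-5-methyl-2-(prop-1-en-2-yl)hex-4-en-1-ol]
Conditions: LiBH4, H2O (1 equiv), Et2O, 0 °C
Reagents that add atoms: none
Why: reductive cleavage of the N-acyl oxazolidinone with LiBH4 should give the primary alcohol and return the auxiliary without touching the α-stereocenter or the alkenes.

Step 4
Reactants: 8 (S)-lavandulol
Product: 9 (S)-lavandulyl iodide [(3S)-3-(iodomethyl)-2,6-dimethylhepta-1,5-diene]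
Conditions: PPh3, I2, imidazole, CH2Cl2, 0 °C (reagent preformed); then 8, 0 °C to rt
Reagents that add atoms: iodine II
Why: Appel-type iodination proceeds by SN2 at the CH2 group and leaves the adjacent stereocenter untouched, and adding the alcohol to the preformed phosphonium reagent keeps free iodine away from the alkenes.

Step 5
Reactants: 10 5-methoxyresorcinol
Product: 11 3-methoxy-5-[(triisopropylsilyl)oxy]phenol
Conditions: (i-Pr)3SiCl (1.0 equiv), imidazole, DMF, 0 °C, diol in excess and recovered
Reagents that add atoms: triisopropylsilyl chloride CC(C)[Si](Cl)(C(C)C)C(C)C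
Why: monosilylation of a symmetrical resorcinol can give only one mono-ether because the two hydroxyls are equivalent.

Step 6
Reactants: 11 3-methoxy-5-[(triisopropylsilyl)oxy]phenol
Product: 12 2-bromo-3-methoxy-5-[(triisopropylsilyl)oxy]phenol
Conditions: NBS (1.0 equiv), i-Pr2NH (10 mol%), CH2Cl2, −78 to 0 °C
Reagents that add atoms: N-bromosuccinimide O=C1CCC(=O)N1Br
Why: amine-catalysed ortho-bromination of a phenol should go to the carbon between OH and OMe, the only free ring position not flanked by the bulky silyloxy group.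

Step 7
Reactants: 13 2,6-dihydroxybenzaldehyde
Product: 14 2,6-bis[(tert-butyldimethylsilyl)oxy]benzaldehyde
Conditions: t-BuMe2SiCl (2.5 equiv), imidazole, DMF, rt
Reagents that add atoms: tert-butyldimethylsilyl chloride CC(C)(C)[Si](C)(C)Cl
Why: standard silylation of both phenols gives ethers that are inert to light and removable by fluoride at the end.

Step 8
Reactants: 14 2,6-bis[(tert-butyldimethylsilyl)oxy]benzaldehyde; 15 diethylphosphonoacetic acid
Product: 17 (E)-3-{2,6-bis[(tert-butyldimethylsilyl)oxy]phenyl}prop-2-enoic acid, via dilithio phosphonoacetate dianion 16 (not isolated)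
Conditions: 15, n-BuLi (2.1 equiv), THF, −78 °C; then 14, −78 °C to rt; cold 1 M HCl to pH 3
Reagents that add atoms: none
Why: Horner–Wadsworth–Emmons olefination with the phosphonoacetic acid dianion should give the (E)-acid directly, avoiding an ester hydrolysis that the aryl silyl ethers would not survive.

Step 9
Reactants: 12 2-bromo-3-methoxy-5-[(triisopropylsilyl)oxy]phenol; 17 (E)-3-{2,6-bis[(tert-butyldimethylsilyl)oxy]phenyl}prop-2-enoic acid
Product: 18 2-bromo-3-methoxy-5-[(triisopropylsilyl)oxy]phenyl (E)-3-{2,6-bis[(tert-butyldimethylsilyl)oxy]phenyl}prop-2-enoate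
Conditions: DCC, DMAP (10 mol%), CH2Cl2, 0 °C to rt
Reagents that add atoms: none
Why: Steglich esterification acylates the only free phenol and thereby fixes which oxygen will become the pyranone oxygen.

Step 10
Reactants: 9 (S)-lavandulyl iodide; 18 2-bromo-3-methoxy-5-[(triisopropylsilyl)oxy]phenyl (E)-3-{2,6-bis[(tert-butyldimethylsilyl)oxy]phenyl}prop-2-enoate
Product: 20 3-methoxy-2-[(2R)-5-methyl-2-(prop-1-en-2-yl)hex-4-en-1-yl]-5-[(triisopropylsilyl)oxy]phenyl (E)-3-{2,6-bis[(tert-butyldimethylsilyl)oxy]phenyl}prop-2-enoate, via (S)-lavandulylzinc iodide 19 (not isolated)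
Conditions: 9, Zn dust, LiCl, THF, 40 °C; then 18, Pd(OAc)2 (3 mol%), SPhos (6 mol%), THF, 25 to 45 °C
Reagents that add atoms: none
Why: zinc insertion into the primary iodide followed by Negishi coupling with the di-ortho-substituted aryl bromide should form the aryl–CH2 bond, the stereocenter being β to zinc and uninvolved, while the ester, enoate and silyl ethers tolerate the organozinc.

Step 11
Reactants: 20 3-methoxy-2-[(2R)-5-methyl-2-(prop-1-en-2-yl)hex-4-en-1-yl]-5-[(triisopropylsilyl)oxy]phenyl (E)-3-{2,6-bis[(tert-butyldimethylsilyl)oxy]phenyl}prop-2-enoate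
Product: 22 (2S)-2-{2,6-bis[(tert-butyldimethylsilyl)oxy]phenyl}-7-methoxy-8-[(2R)-5-methyl-2-(prop-1-en-2-yl)hex-4-en-1-yl]-5-[(triisopropylsilyl)oxy]-2,3-dihydro-4H-chromen-4-one, via 2'-hydroxychalcone 21 (not isolated)
Conditions: hν (300 nm), degassed toluene (5 mM), 0 °C, until 20 is consumed; then, in the dark, 9-amino-9-deoxy-epi-quinidine-derived 3,5-bis(trifluoromethyl)phenyl thiourea (10 mol%), −20 °C; filtration through silica
Reagents that add atoms: none
Why: Excitation of the aryl ester should cleave the O1–acyl bond homolytically, and the caged aryloxyl/cinnamoyl radical pair should recombine at C4a, the only free position ortho to O1 because C8 carries the lavandulyl group, to give after tautomerisation the hydrogen-bonded 2'-hydroxychalcone 21 (photo-Fries rearrangement, the known behaviour of aryl cinnamates). In the dark the bifunctional amine–thiourea catalyst should then bind the ketone through its thiourea and deprotonate O1–H with its quinuclidine nitrogen, so that O1 adds to the enone carbon C2 in an intramolecular oxa-Michael addition, the known organocatalytic closure of 2'-hydroxychalcones to flavanones. This closes ring C in the 6-endo-trig mode, and together the two events form C4–C4a and O1–C2 in one flask. The C2 stereocenter is set by the catalyst, which should deliver the phenoxide to one face of the (E)-enone to give the 2S configuration, the remote lavandulyl stereocenter having no influence. The step needs ortho over para recombination, favoured by in-cage recombination in a non-polar solvent at low temperature and by the para carbon C6 being flanked by OMe and OSi(i-Pr)3, and it needs unambiguous ring closure, secured because the former ester oxygen is the only free phenol. Kinetic control at −20 °C and a neutral work-up should prevent erosion of C2 through the reversible ring opening.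

Step 12
Reactants: 22 (2S)-2-{2,6-bis[(tert-butyldimethylsilyl)oxy]phenyl}-7-methoxy-8-[(2R)-5-methyl-2-(prop-1-en-2-yl)hex-4-en-1-yl]-5-[(triisopropylsilyl)oxy]-2,3-dihydro-4H-chromen-4-one
Product: 23 exiguaflavanone B
Conditions: Bu4NF (3.3 equiv), AcOH (3.3 equiv), THF, 0 °C
Reagents that add atoms: none
Why: fluoride cleaves the three aryl silyl ethers, and acetic acid buffering keeps the phenols protonated so that neither ring opening nor epimerisation at C2 should occur.

**Compound list**

1 | (S)-4-benzyl-2-oxazolidinone | O=C1N[C@@H](Cc2ccccc2)CO1 | starting material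
2 | 3-methylbut-2-enoyl chloride | CC(C)=CC(=O)Cl | starting material
3 | lithium salt of 1 (N-lithio oxazolidinone) | [Li+].O=C1[N-][C@@H](Cc2ccccc2)CO1 | intermediate
4 | (S)-4-benzyl-3-(3-methylbut-2-enoyl)oxazolidin-2-one | CC(C)=CC(=O)N1[C@@H](Cc2ccccc2)COC1=O | intermediate
5 | prenyl bromide (1-bromo-3-methylbut-2-ene) | CC(C)=CCBr | starting material
6 | sodium Z-dienolate of 4 | [Na+].C=C(C)/C=C(\[O-])N1[C@@H](Cc2ccccc2)COC1=O | intermediate
7 | (S)-4-benzyl-3-[(2S)-5-methyl-2-(prop-1-en-2-yl)hex-4-enoyl]oxazolidin-2-one | C=C(C)[C@H](CC=C(C)C)C(=O)N1[C@@H](Cc2ccccc2)COC1=O | intermediate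
8 | (S)-lavandulol [(2S)-5-methyl-2-(prop-1-en-2-yl)hex-4-en-1-ol] | C=C(C)[C@H](CC=C(C)C)CO | intermediate
9 | (S)-lavandulyl iodide [(3S)-3-(iodomethyl)-2,6-dimethylhepta-1,5-diene] | C=C(C)[C@H](CC=C(C)C)CI | intermediate
10 | 5-methoxyresorcinol | COc1cc(O)cc(O)c1 | starting material
11 | 3-methoxy-5-[(triisopropylsilyl)oxy]phenol | COc1cc(O)cc(O[Si](C(C)C)(C(C)C)C(C)C)c1 | intermediate
12 | 2-bromo-3-methoxy-5-[(triisopropylsilyl)oxy]phenol | COc1cc(O[Si](C(C)C)(C(C)C)C(C)C)cc(O)c1Br | intermediate
13 | 2,6-dihydroxybenzaldehyde | O=Cc1c(O)cccc1O | starting material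
14 | 2,6-bis[(tert-butyldimethylsilyl)oxy]benzaldehyde | O=Cc1c(O[Si](C)(C)C(C)(C)C)cccc1O[Si](C)(C)C(C)(C)C | intermediate
15 | diethylphosphonoacetic acid | CCOP(=O)(CC(=O)O)OCC | starting material
16 | dilithio dianion of 15 | [Li+].[Li+].CCOP(=O)([CH-]C([O-])=O)OCC | intermediate
17 | (E)-3-{2,6-bis[(tert-butyldimethylsilyl)oxy]phenyl}prop-2-enoic acid | OC(=O)/C=C/c1c(O[Si](C)(C)C(C)(C)C)cccc1O[Si](C)(C)C(C)(C)C | intermediate
18 | 2-bromo-3-methoxy-5-[(triisopropylsilyl)oxy]phenyl (E)-3-{2,6-bis[(tert-butyldimethylsilyl)oxy]phenyl}prop-2-enoate | COc1cc(O[Si](C(C)C)(C(C)C)C(C)C)cc(OC(=O)/C=C/c2c(O[Si](C)(C)C(C)(C)C)cccc2O[Si](C)(C)C(C)(C)C)c1Br | intermediate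
19 | (S)-lavandulylzinc iodide | C=C(C)[C@H](CC=C(C)C)C[Zn]I | intermediate
20 | 3-methoxy-2-[(2R)-5-methyl-2-(prop-1-en-2-yl)hex-4-en-1-yl]-5-[(triisopropylsilyl)oxy]phenyl (E)-3-{2,6-bis[(tert-butyldimethylsilyl)oxy]phenyl}prop-2-enoate | C=C(C)[C@H](CC=C(C)C)Cc1c(OC)cc(O[Si](C(C)C)(C(C)C)C(C)C)cc1OC(=O)/C=C/c1c(O[Si](C)(C)C(C)(C)C)cccc1O[Si](C)(C)C(C)(C)C | intermediate
21 | (E)-3-{2,6-bis[(tert-butyldimethylsilyl)oxy]phenyl}-1-{2-hydroxy-4-methoxy-3-[(2R)-5-methyl-2-(prop-1-en-2-yl)hex-4-en-1-yl]-6-[(triisopropylsilyl)oxy]phenyl}prop-2-en-1-one | C=C(C)[C@H](CC=C(C)C)Cc1c(OC)cc(O[Si](C(C)C)(C(C)C)C(C)C)c(C(=O)/C=C/c2c(O[Si](C)(C)C(C)(C)C)cccc2O[Si](C)(C)C(C)(C)C)c1O | intermediate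
22 | (2S)-2-{2,6-bis[(tert-butyldimethylsilyl)oxy]phenyl}-7-methoxy-8-[(2R)-5-methyl-2-(prop-1-en-2-yl)hex-4-en-1-yl]-5-[(triisopropylsilyl)oxy]-2,3-dihydro-4H-chromen-4-one | C=C(C)[C@H](CC=C(C)C)Cc1c(OC)cc(O[Si](C(C)C)(C(C)C)C(C)C)c2c1O[C@H](c1c(O[Si](C)(C)C(C)(C)C)cccc1O[Si](C)(C)C(C)(C)C)CC2=O | intermediate
23 | exiguaflavanone B [(2S)-2-(2,6-dihydroxyphenyl)-5-hydroxy-7-methoxy-8-[(2R)-5-methyl-2-(prop-1-en-2-yl)hex-4-en-1-yl]-2,3-dihydro-4H-chromen-4-one] | C=C(C)[C@H](CC=C(C)C)Cc1c(OC)cc(O)c2c1O[C@H](c1c(O)cccc1O)CC2=O | target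

**Step count and risks**

Total step count: 12. Longest linear sequence: 7 steps (steps 1, 2, 3, 4, 10, 11, 12).

Steps most likely to fail:

Step 11. The radical pair may recombine at the para carbon C6 or escape the cage. Light may also isomerise the chalcone to its Z form or close the ring before the catalyst is present, and the catalysed closure may show poor facial selectivity; each of these erodes the configuration at C2. The fallback gives up asymmetric ring closure and instead removes the wrong C2 epimer under catalyst control. It sets out from 20, which is irradiated as before to chalcone 21. The chalcone is then cyclised without stereocontrol (DBU, 10 mol%, toluene, rt) to 22 together with its C2 epimer, the (2R)-flavanone F1. Asymmetric transfer hydrogenation with Cp*RhCl[(R,R)-TsDPEN] (1 mol%), HCO2H/Et3N, EtOAc, rt should reduce only the matched epimer F1 to the cis-(2R,4R)-flavan-4-ol F2. Chromatography removes F2 and the route is rejoined at 22.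

Step 6. Bromination may occur para to the hydroxyl despite the flanking silyloxy group, or run on to polybromination. The fallback replaces electrophilic substitution by directed ortho-metalation. It sets out from 11, which is converted with MOMCl and i-Pr2NEt in CH2Cl2 to the MOM ether 1-methoxy-3-(methoxymethoxy)-5-[(triisopropylsilyl)oxy]benzene F3. n-BuLi in THF at 0 °C should lithiate only between OMOM and OMe, and BrCCl2CCl2Br then gives 2-bromo-1-methoxy-3-(methoxymethoxy)-5-[(triisopropylsilyl)oxy]benzene F4. HCl in MeOH at rt removes the MOM group, acceptable here because no lavandulyl group is yet present, and the route is rejoined at 12.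

Step 10. The hindered arylpalladium intermediate may be diverted by the neighbouring cinnamate (insertion into its C=C bond), or oxidative addition may be so slow that the organozinc is lost by protonation or β-hydride elimination. The fallback reverses the order of the two unions so that no ester or enoate is present during the coupling. It sets out from 12, which is coupled with organozinc 19 (from 9) under Pd(OAc)2/SPhos in THF with slow addition of the zinc reagent, conditions known to tolerate a free phenol. This gives 3-methoxy-2-[(2R)-5-methyl-2-(prop-1-en-2-yl)hex-4-en-1-yl]-5-[(triisopropylsilyl)oxy]phenol F5, which is esterified with 17 (DCC, DMAP, CH2Cl2), and the route is rejoined at 20.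

Further compounds
F1 | step 11 | (2R)-2-{2,6-bis[(tert-butyldimethylsilyl)oxy]phenyl}-7-methoxy-8-[(2R)-5-methyl-2-(prop-1-en-2-yl)hex-4-en-1-yl]-5-[(triisopropylsilyl)oxy]-2,3-dihydro-4H-chromen-4-one | C=C(C)[C@H](CC=C(C)C)Cc1c(OC)cc(O[Si](C(C)C)(C(C)C)C(C)C)c2c1O[C@@H](c1c(O[Si](C)(C)C(C)(C)C)cccc1O[Si](C)(C)C(C)(C)C)CC2=O
F2 | step 11 | (2R,4R)-2-{2,6-bis[(tert-butyldimethylsilyl)oxy]phenyl}-7-methoxy-8-[(2R)-5-methyl-2-(prop-1-en-2-yl)hex-4-en-1-yl]-5-[(triisopropylsilyl)oxy]chroman-4-ol | C=C(C)[C@H](CC=C(C)C)Cc1c(OC)cc(O[Si](C(C)C)(C(C)C)C(C)C)c2c1O[C@@H](c1c(O[Si](C)(C)C(C)(C)C)cccc1O[Si](C)(C)C(C)(C)C)C[C@H]2O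
F3 | step 6 | 1-methoxy-3-(methoxymethoxy)-5-[(triisopropylsilyl)oxy]benzene | COCOc1cc(OC)cc(O[Si](C(C)C)(C(C)C)C(C)C)c1
F4 | step 6 | 2-bromo-1-methoxy-3-(methoxymethoxy)-5-[(triisopropylsilyl)oxy]benzene | COCOc1cc(O[Si](C(C)C)(C(C)C)C(C)C)cc(OC)c1Br
F5 | step 10 | 3-methoxy-2-[(2R)-5-methyl-2-(prop-1-en-2-yl)hex-4-en-1-yl]-5-[(triisopropylsilyl)oxy]phenol | C=C(C)[C@H](CC=C(C)C)Cc1c(OC)cc(O[Si](C(C)C)(C(C)C)C(C)C)cc1O
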